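Assumption: the target has no stereocentre, so "single enantiomer" is read as the single (E)-enone isomer drawn.

## Retrosynthetic overview

1. Ring B is bought intact; its only cut is the aryl–prenyl bond: 4-hydroxybenzaldehyde 1 + prenyl bromide 2 give aldehyde 3.
2. The chromene is cut down to three open-chain pieces: silyl enol ether 4 (through dienolate 5) gives diene 6; the others are ynone 7 and enal 8.
3. Both chromene rings are made in one flask: 6 + 7 close ring A by Diels–Alder benzannulation (adduct 9, resorcinol ketone 10); 10 + 8 close the pyran ring by condensation and 6π oxa-cyclisation (quinone methide 11), giving acetylchromene 12.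
4. Last bond is the enone C=C: 12 + 3 give aldol 13, then target 14 (Claisen–Schmidt).
5. Ring order: ring A first, pyran ring second, same operation; ring B is never made or broken.

## Route

Step 1
Reactants: 1 4-hydroxybenzaldehyde; 2 1-bromo-3-methylbut-2-ene (prenyl bromide)
Product: 3 4-hydroxy-3-(3-methylbut-2-en-1-yl)benzaldehyde
Conditions: KOH (1.1 equiv, 10% aq.), H2O, rt, 48 h; then dilute HCl to pH 5
Reagents that add atoms: none
Why: Phenoxide C-alkylation (SN2 of an ambident phenoxide at a primary allylic bromide): in water the oxygen is shielded by hydrogen bonding, so a useful share of the alkylation goes to the ortho carbon (para is blocked by CHO), the dienone re-aromatises to 3, and the O-prenyl ether by-product is separated.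

Step 2
Reactants: 4 methyl 3-(trimethylsilyloxy)but-2-enoate (E/Z mixture)
Product: 6 1-methoxy-1,3-bis(trimethylsilyloxy)buta-1,3-diene, via lithium dienolate 5 (not isolated)
Conditions: LiN(i-Pr)2 (1.1 equiv), THF, −78 °C, 1 h; then Me3SiCl (1.2 equiv), −78 °C → rt; distil
Reagents that add atoms: chlorotrimethylsilane, C[Si](C)(C)Cl
Why: LiN(i-Pr)2 removes a γ-proton of the β-silyloxy enoate to give cross-conjugated ester dienolate 5, which the hard silicon electrophile traps on oxygen (O-silylation of an ester dienolate, the standard route to this 1,3-bis(silyloxy)diene); the geometry of 4 is erased and that of the new ketene acetal is irrelevant because that carbon becomes aromatic in step 3.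

Step 3
Reactants: 6 1-methoxy-1,3-bis(trimethylsilyloxy)buta-1,3-diene; 7 but-3-yn-2-one; 8 3-methylbut-2-enal (prenal)
Product: 12 1-(5-hydroxy-2,2-dimethyl-2H-chromen-6-yl)ethan-1-one, via Diels–Alder adduct 9 (not isolated), via 2,4-dihydroxyacetophenone 10 (not isolated), via ortho-quinone methide 11 (not isolated)
Conditions: 6 (1.05 equiv), 7 (1.0 equiv), PhMe, −20 °C → rt, 12 h; then MeOH (5 equiv), rt, 1 h; then 8 (1.5 equiv), ethylenediammonium diacetate (20 mol%), 110 °C, 12 h
Reagents that add atoms: none
Why: Proposed new method: one-flask Diels–Alder benzannulation followed by enal chromenylation, in which the nucleophilic CH2 terminus of the 1,1,3-trioxygenated diene 6 bonds to the unsubstituted alkyne carbon of 7, so the acetyl group in adduct 9 sits ortho to the former ketene acetal carbon and para to the enol ether carbon; methanolysis of the two silyl groups collapses the ketal with loss of methanol to aromatic 10 (ring A); ethylenediammonium diacetate then condenses 8 at the carbon between the two oxygens, water is lost to quinone methide 11, and a 6π oxa-electrocyclisation through the free para oxygen (the ortho hydroxyl stays hydrogen-bonded to the acetyl group) closes the pyran ring; the closest known reactions are Diels–Alder aromatisations of Danishefsky- and Brassard-type silyloxydienes with alkynones and the amine-salt-catalysed condensation of resorcinols with enals, which have not been run in sequence in one pot; no stereocentre is formed.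

Step 4
Reactants: 12 1-(5-hydroxy-2,2-dimethyl-2H-chromen-6-yl)ethan-1-one; 3 4-hydroxy-3-(3-methylbut-2-en-1-yl)benzaldehyde
Product: 14 (E)-1-(5-hydroxy-2,2-dimethyl-2H-chromen-6-yl)-3-[4-hydroxy-3-(3-methylbut-2-en-1-yl)phenyl]prop-2-en-1-one (paratocarpin B), via aldol adduct 13 (not isolated)
Conditions: KOH (60% aq., 12 equiv), EtOH, 0 °C → rt, 48 h; then 1 M HCl, 0 °C, to pH 4
Reagents that add atoms: none
Why: Claisen–Schmidt condensation: the methyl ketone enolate of 12 adds to the non-enolisable aldehyde 3 and aldol 13 loses water by E1cB to the conjugated enone, formed as the thermodynamically preferred (E) isomer, the only stereochemical element of the target; the racemic carbinol centre of 13 disappears and cold acidification avoids flavanone closure.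

## Compound list

1 | 4-hydroxybenzaldehyde | O=Cc1ccc(O)cc1 | starting material
2 | 1-bromo-3-methylbut-2-ene (prenyl bromide) | CC(C)=CCBr | starting material
3 | 4-hydroxy-3-(3-methylbut-2-en-1-yl)benzaldehyde | CC(C)=CCc1cc(C=O)ccc1O | intermediate
4 | methyl 3-(trimethylsilyloxy)but-2-enoate (E/Z mixture, geometry erased in step 2) | COC(=O)C=C(C)O[Si](C)(C)C | starting material
5 | lithium 1-methoxy-3-(trimethylsilyloxy)buta-1,3-dien-1-olate (not isolated) | [Li+].[O-]C(OC)=CC(=C)O[Si](C)(C)C | intermediate
6 | 1-methoxy-1,3-bis(trimethylsilyloxy)buta-1,3-diene (ketene acetal geometry undefined and irrelevant) | C=C(O[Si](C)(C)C)C=C(OC)O[Si](C)(C)C | intermediate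
7 | but-3-yn-2-one | CC(=O)C#C | starting material
8 | 3-methylbut-2-enal (prenal) | CC(C)=CC=O | starting material
9 | 1-[6-methoxy-4,6-bis(trimethylsilyloxy)cyclohexa-1,4-dien-1-yl]ethan-1-one (racemic, not isolated) | CC(=O)C1=CCC(O[Si](C)(C)C)=CC1(OC)O[Si](C)(C)C | intermediate
10 | 1-(2,4-dihydroxyphenyl)ethan-1-one (2,4-dihydroxyacetophenone, not isolated) | CC(=O)c1ccc(O)cc1O | intermediate
11 | (2Z)-4-acetyl-3-hydroxy-2-(3-methylbut-2-en-1-ylidene)cyclohexa-3,5-dien-1-one (not isolated) | CC(C)=C/C=C1\C(=O)C=CC(C(C)=O)=C1O | intermediate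
12 | 1-(5-hydroxy-2,2-dimethyl-2H-chromen-6-yl)ethan-1-one | CC(=O)c1ccc2c(c1O)C=CC(C)(C)O2 | intermediate
13 | 3-hydroxy-1-(5-hydroxy-2,2-dimethyl-2H-chromen-6-yl)-3-[4-hydroxy-3-(3-methylbut-2-en-1-yl)phenyl]propan-1-one (racemic, not isolated) | CC(C)=CCc1cc(C(O)CC(=O)c2ccc3c(c2O)C=CC(C)(C)O3)ccc1O | intermediate
14 | (E)-1-(5-hydroxy-2,2-dimethyl-2H-chromen-6-yl)-3-[4-hydroxy-3-(3-methylbut-2-en-1-yl)phenyl]prop-2-en-1-one (paratocarpin B) | CC(C)=CCc1cc(/C=C/C(=O)c2ccc3c(c2O)C=CC(C)(C)O3)ccc1O | target

## Step count and risks

Total step count: 4. Longest linear sequence: 3 steps (4 → 6 → 12 → 14).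

**Most likely to fail, first: step 3.** The two ring closures have not been run back to back; the ynone may oligomerise and the silicon by-products or leftover diene may disturb the enal condensation. The fallback sets out from 10, isolated by working up after the methanol stage (10 is also sold). 3-Chloro-3-methylbut-1-yne (K2CO3, KI, acetone, reflux) alkylates the free 4-hydroxyl to give 1-{2-hydroxy-4-[(2-methylbut-3-yn-2-yl)oxy]phenyl}ethan-1-one F1. Heating F1 in N,N-diethylaniline at 190 °C brings about the aryl propargyl ether Claisen shift to the carbon between the oxygens. Enolisation gives 1-[2,4-dihydroxy-3-(3-methylbuta-1,2-dien-1-yl)phenyl]ethan-1-one F2. Its 1,5-hydrogen shift leads to quinone methide 11, and the same 6π closure brings the sequence back to the route at 12. The pyran ring is thus made by a sigmatropic cascade instead of an enal condensation, and in separate operations.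

**Second: step 1.** O-alkylation and double alkylation compete, so the yield of 3 is low (typically a quarter to a third). The fallback sets out from 1. 3-Chloro-3-methylbut-1-yne (K2CO3, KI, acetone, reflux) gives 4-[(2-methylbut-3-yn-2-yl)oxy]benzaldehyde F3. Semi-hydrogenation (H2, Pd/CaCO3 poisoned with Pb(OAc)2, quinoline, EtOAc, rt) gives 4-[(2-methylbut-3-en-2-yl)oxy]benzaldehyde F4. Heating F4 in N,N-diethylaniline at 180 °C effects the aromatic Claisen rearrangement, which delivers the allyl unit to the ortho carbon with inversion of its ends, and so returns to the route at 3. The prenyl group is then placed by an intramolecular shift instead of a direct C-alkylation.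

**Third: step 4.** The aldehyde is deactivated as its phenoxide and the 2'-hydroxychalcone can close to the flavanone. The fallback sets out from 3. ClCH2OCH3 (K2CO3, acetone, rt) gives 4-(methoxymethoxy)-3-(3-methylbut-2-en-1-yl)benzaldehyde F5. Condensation of F5 with 12 (KOH, EtOH, rt) gives (E)-1-(5-hydroxy-2,2-dimethyl-2H-chromen-6-yl)-3-[4-(methoxymethoxy)-3-(3-methylbut-2-en-1-yl)phenyl]prop-2-en-1-one F6. Brief treatment of F6 with 1 M HCl in MeOH at rt removes the acetal and returns to the route at 14. The electrophile is then a neutral ether-protected aldehyde, at the cost of two extra operations.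

Further compounds
F1 | step 3 | 1-{2-hydroxy-4-[(2-methylbut-3-yn-2-yl)oxy]phenyl}ethan-1-one | CC(=O)c1ccc(OC(C)(C)C#C)cc1O
F2 | step 3 | 1-[2,4-dihydroxy-3-(3-methylbuta-1,2-dien-1-yl)phenyl]ethan-1-one | CC(=O)c1ccc(O)c(C=C=C(C)C)c1O
F3 | step 1 | 4-[(2-methylbut-3-yn-2-yl)oxy]benzaldehyde | C#CC(C)(C)Oc1ccc(C=O)cc1
F4 | step 1 | 4-[(2-methylbut-3-en-2-yl)oxy]benzaldehyde | C=CC(C)(C)Oc1ccc(C=O)cc1
F5 | step 4 | 4-(methoxymethoxy)-3-(3-methylbut-2-en-1-yl)benzaldehyde | COCOc1ccc(C=O)cc1CC=C(C)C
F6 | step 4 | (E)-1-(5-hydroxy-2,2-dimethyl-2H-chromen-6-yl)-3-[4-(methoxymethoxy)-3-(3-methylbut-2-en-1-yl)phenyl]prop-2-en-1-one | COCOc1ccc(/C=C/C(=O)c2ccc3c(c2O)C=CC(C)(C)O3)cc1CC=C(C)C
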